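(The runs come from a simulation with constants of no real substance.)

The forecaster and a colleague looked at the same two runs, zeta and theta, and disagreed about what the partner does in the new flask.

| setting | zeta | theta | flask |
|---|---|---|---|
| substrate | 13 mM | 13 mM | 13 mM |
| partner | 9.2 mM | 21 mM | 13.7 mM |
| remark | run made earlier | run made earlier |  |
| time |  |  | 8.0 d |

- zeta (time / d: substrate / %, product / %, open intermediate / %): 0.333: 79.4, 1.6, 18.9; 1.04: 76.7, 4.5, 17.8; 1.67: 76.5, 5.2, 18.0; 3.00: 76.5, 5.3, 18.4; 4.00: 76.6, 5.9, 18.1; 5.00: 76.1, 5.2, 18.0; 6.00: 76.0, 5.6, 18.4
- theta (time / d: substrate / %, product / %, open intermediate / %): 0.500: 76.1, 6.0, 17.2; 0.833: 73.0, 9.0, 17.5; 1.25: 72.4, 11.0, 17.5; 1.67: 71.5, 11.1, 17.3; 3.00: 71.9, 11.2, 17.1; 4.00: 71.5, 11.5, 17.4; 6.00: 71.3, 11.0, 17.6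

(standard deviation of a reading: 0.3 percentage points)

- on the list of suspects stand: substrate <-> open intermediate; partner -> second intermediate; open intermediate + second intermediate <-> product

* conversion of substrate at 8.0 d
* amount of product at 8.0 d, in percent of the substrate charged
* amount of open intermediate at 8.0 d, in percent of the substrate charged

Both saw that product stops rising by about 1.67 d. On that plateau zeta averages 5.50% of product and 18.2% of open intermediate, and theta 11.2% and 17.4%.

The colleague counts partner: each charge yields a constant share of itself as product, zeta's reading is 7.77% of the partner charged, and zeta is the nearer run, so the flask should reach 8.19%.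

The forecaster treats the plateau as an equilibrium and says of her two quotients, “These agree fairly well, with a slight drift.” She forecasts 25.6% conversion, 7.7% of product and 17.9% of open intermediate, so the colleague's number lies above her range.

My own reckoning takes the same form. I divide c_product by c_open intermediate and by c_second intermediate, taking the last as partner charged minus product, and I expect the ratio of product to open intermediate to be first order in c_second intermediate. Zeta gives 35.6 /M and theta 33.1 /M, and their mean 34.3 /M is the holding quotient. With open intermediate at 19.4% of what is not product, the balance gives 7.80% of product, slightly above her number.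

The flask gives 25.6% conversion, 7.71% of product and 17.9% of open intermediate, so the forecast stands and the colleague is high by 0.48 percentage points.

    substrate ⇌ open intermediate (K = 0.240, k = 0.150 /h)
    partner → second intermediate (k = 0.120 /h)
    open intermediate + second intermediate ⇌ product (K = 34.0 /M, k = 5.40 /M/h)

The relaxation half-life of the step joining open intermediate and second intermediate to product, both ways together, is 0.120 d at 8.00 d, short against the flask's 8.0 d, and the flask holds 7.71% of product at 4.00 d and 7.71% at 80.0 d, which is thermodynamic control. With the 12.7 mM of second intermediate standing in the flask at 8.00 d, the holding quotient 34.3 /M puts product at 0.436 times open intermediate, while the flask's product is 7.32% of the partner charged, less than zeta's reading.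

In the neighbour flask with 5.5 mM of partner, the holding quotient gives 3.27% of product and the colleague's share gives 3.29%, so at this small charge his view serves as well. That neighbour flask computes to 3.23%.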